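**Assumption:** every intermediate carries the locants of the target's decalin (C1–C10; C17 = exocyclic CH2 on C8; C18 = CH2O on C4; side chain C11–C16 with the methyl on C13, the carbinol at C15 and the lactone CH at C16; β = face of the C10 methyl). In the hydrindane intermediates C9 is absent and C8 is bonded to C10. In these locants the target is 4R,5R,6S,9S,10R,13E,15S,16S.

## Retrosynthetic overview

1. Target ⇒ desilylation of 21 ⇒ C8=CH2 by methylenation of ketone 20 ⇒ C15–C16 by vinylogous Mukaiyama aldol of enal 16 with siloxyfuran 18 (butenolide brought in intact, last).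
2. 16 ⇒ C11–C12 by vinylogous Mukaiyama–Michael addition of prenal dienol ether 14 to exo-enone 12.
3. 12 ⇒ ring B by one-carbon semipinacol ring expansion of vinyl carbinol 11 (trans-hydrindane → trans-decalin; C10 shifts from C8 to C9).
4. Hydrindanone 9 ⇒ C5-H/C6-OH by hydroboration of a Δ5 alkene; C4 by formaldehyde ene reaction on Δ4 alkene 5 ⇒ Hajos–Parrish enedione 4 ⇒ 1 + 2.
5. Ring order: cyclopentane (from 1) → ring A (aldol) → ring B (expansion of the five-membered ring) → butenolide.

## Route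

**Step 1**
Reactants: 1 2-methylcyclopentane-1,3-dione; 2 pent-1-en-3-one
Product: 3 2-methyl-2-(3-oxopentyl)cyclopentane-1,3-dione
Conditions: H2O, AcOH (cat.), 70 °C
Reagents that add atoms: none
Why: Michael addition of the acidic cyclic 1,3-dione to the enone gives the prochiral triketone (no stereocentre yet).

**Step 2**
Reactants: 3 2-methyl-2-(3-oxopentyl)cyclopentane-1,3-dione
Product: 4 (7aS)-4,7a-dimethyl-2,3,7,7a-tetrahydro-1H-indene-1,5(6H)-dione
Conditions: (S)-phenylalanine (1 equiv), (+)-CSA (0.5 equiv), MeCN, reflux; recrystallise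
Reagents that add atoms: none
Why: Hajos–Parrish–Eder–Sauer–Wiechert enamine aldol condensation, in which the (S)-amino acid selects one of the two enantiotopic ring carbonyls and so sets C10 (7aS, 10β-methyl) while closing ring A.

**Step 3**
Reactants: 4 (7aS)-enedione
Product: 5 (1S,7aS)-4,7a-dimethyl-2,3,5,6,7,7a-hexahydro-1H-inden-1-ol (Δ4(5) alkene, 8β-OH)
Conditions: LiAlH4 (2 equiv), AlCl3 (6 equiv), Et2O, 0 °C → reflux
Reagents that add atoms: none
Why: Mixed chloroalane reduction: the saturated C8 ketone gives the 8β-alcohol (hydride from the α face, anti to the angular methyl), while the enone is reduced through its allylic aluminate and allyl cation, with hydride at the less hindered C3, to the tetrasubstituted Δ4 alkene.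

**Step 4**
Reactants: 5 Δ4(5)-alkenol
Product: 6 (1S,4R,7aS)-4-(hydroxymethyl)-4,7a-dimethyl-2,4,5,6,7,7a-hexahydro-1H-inden-1-ol (Δ5(6); 4α-CH2OH, 4β-CH3)
Conditions: (CH2O)n, Me2AlCl (3 equiv), CH2Cl2, 0 °C → rt
Reagents that add atoms: formaldehyde (from paraformaldehyde), C=O
Why: Lewis-acid-promoted carbonyl-ene reaction: formaldehyde bonds to C4 (the alkene carbon not flanked by the quaternary C10) from the α face opposite the angular methyl, and the only allylic hydrogen available on the C5 side (C6-H) is transferred, which sets C4 (α-CH2OH, β-CH3) and moves the alkene to C5=C6.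

**Step 5**
Reactants: 6 Δ5(6)-diol
Product: 7 4α-(hydroxymethyl)-4β,10β-dimethyl-5α-H-hydrindane-6α,8β-diol (trans-fused triol)
Conditions: BH3·THF (4 equiv), THF, 0 °C → rt; then NaOH, H2O2
Reagents that add atoms: hydrogen peroxide, OO
Why: Hydroboration–oxidation: B–H adds syn from the α face (the β face is blocked by the C4β and C10β methyls and the C18–O–B tether sits on the α face) with boron on the less substituted C6, and oxidation with retention gives 5α-H (trans fusion) and 6α-OH.

**Step 6**
Reactants: 7 triol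
Product: 8 6α,18-O-(1,1,3,3-tetraisopropyldisiloxane-1,3-diyl) ether of 7 (8β-OH free)
Conditions: TIPDSCl2 (1.05 equiv), imidazole, DMF, 0 °C
Reagents that add atoms: 1,3-dichloro-1,1,3,3-tetraisopropyldisiloxane, CC(C)[Si](Cl)(C(C)C)O[Si](Cl)(C(C)C)C(C)C
Why: The disiloxane silylates the primary C18-OH first and then closes onto the only proximal hydroxyl (the cis, peri C6α-OH), leaving the remote C8-OH free (bridging silyl protection).

**Step 7**
Reactants: 8 silylene-protected alcohol
Product: 9 the corresponding trans-hydrindan-8-one (6α,18-O-TIPDS)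
Conditions: Dess–Martin periodinane, NaHCO3, CH2Cl2, rt
Reagents that add atoms: none
Why: Dess–Martin oxidation of the only free (secondary) alcohol under non-basic conditions that do not eliminate the β-silyloxy group.

**Step 8**
Reactants: 9 trans-hydrindan-8-one; 10 vinylmagnesium bromide
Product: 11 8α-vinyl-8β-hydroxy trans-hydrindane (6α,18-O-TIPDS)
Conditions: CeCl3, THF, −78 °C
Reagents that add atoms: none
Why: Organocerium 1,2-addition (non-basic, so no enolisation or β-elimination) from the α face opposite the angular methyl, as with 17-keto steroids; the C8 configuration is lost in the next step.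

**Step 9**
Reactants: 11 vinyl carbinol
Product: 12 trans-decalin exo-enone: 9-methylidene-8-oxo, 4α-CH2O/4β,10β-dimethyl, 5α-H, 6α-O (6,18-O-TIPDS)
Conditions: Pd(MeCN)4(BF4)2 (10 mol %), 1,4-benzoquinone (1.5 equiv), 4 Å MS, THF, 0 °C → rt
Reagents that add atoms: none
Why: Proposed new method: a Pd(II)-catalysed oxidative semipinacol ring expansion, so far shown for strained 1-vinylcyclobutanols, applied to an unstrained 1-vinylcyclopentanol; the Pd(II)-activated vinyl group is attacked by the antiperiplanar C8–C10 σ bond (the quaternary carbon is the better migrating group and the shift relieves trans-hydrindane strain) as the carbinol becomes the C8 ketone, β-hydride elimination from C11–Pd (only C9-H is available, and C10 is quaternary so the alkene cannot move into the ring) releases the exo-enone and benzoquinone reoxidises Pd(0); closest known reaction types are the Pd(II) ring expansion of vinylcyclobutanols to 2-methylenecyclopentanones and halonium-induced semipinacol rearrangements of allylic alcohols.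

**Step 10**
Reactants: 13 3-methylbut-2-enal
Product: 14 (E)-trimethyl[(3-methylbuta-1,3-dien-1-yl)oxy]silane
Conditions: TMSCl, Et3N, ZnCl2 (cat.), MeCN, 40 °C
Reagents that add atoms: chlorotrimethylsilane, C[Si](C)(C)Cl
Why: γ-Deprotonative O-silylation of the enal gives the cross-conjugated silyl dienol ether (standard dienol ether formation).

**Step 11**
Reactants: 12 exo-enone; 14 silyl dienol ether
Product: 16 9β-[(3E)-3-methyl-5-oxopent-3-en-1-yl] trans-decalin-8-one (9α-H; 6,18-O-TIPDS), via C8 trimethylsilyl enol ether 15 (not isolated)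
Conditions: TMSOTf (10 mol %), CH2Cl2, −78 °C, 14 added slowly to 12 (1.2 equiv); then 1 M HCl, THF, 0 °C
Reagents that add atoms: none
Why: Vinylogous Mukaiyama–Michael addition: the dienol ether attacks the unhindered exocyclic CH2 through its γ carbon (open transition state, s-trans diene giving the E enal), and acid hydrolysis of the silyl enol ether protonates and equilibrates C9 to the equatorial 9β side chain (9α-H).

**Step 12**
Reactants: 17 4-methylfuran-2(5H)-one
Product: 18 trimethyl[(4-methylfuran-2-yl)oxy]silane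
Conditions: TMSOTf, Et3N, Et2O, 0 °C
Reagents that add atoms: trimethylsilyl trifluoromethanesulfonate, C[Si](C)(C)OS(=O)(=O)C(F)(F)F
Why: Soft enolisation and O-silylation of the butenolide gives the aromatic 2-silyloxyfuran.

**Step 13**
Reactants: 16 keto-enal; 18 silyloxyfuran
Product: 20 (15S,16S)-15-hydroxy butenolide 8-ketone (6,18-O-TIPDS), via 15-O-trimethylsilyl ether 19 (not isolated)
Conditions: Ti(Oi-Pr)4 (20 mol %), (R)-BINOL (20 mol %), Et2O, −20 °C; then citric acid, MeOH
Reagents that add atoms: none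
Why: Catalytic asymmetric vinylogous Mukaiyama aldol reaction at the aldehyde only (the hindered ketone is inert): the open, Diels–Alder-like transition state of silyloxyfurans gives the threo (like) C15/C16 pair and the BINOL–Ti complex selects the aldehyde face for 15S,16S (antipode assigned by analogy with aliphatic aldehydes; it is to be confirmed on prenal and (S)-BINOL used if the sense is reversed).

**Step 14**
Reactants: 20 keto butenolide
Product: 21 8(17)-methylidene compound (6,18-O-TIPDS-protected target)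
Conditions: Zn, CH2Br2, TiCl4, THF–CH2Cl2, 0 °C → rt
Reagents that add atoms: dibromomethane, BrCBr
Why: Lombardo methylenation, a non-basic Zn/Ti gem-dimetallic olefination that converts hindered, epimerisable ketones without touching lactones, free hydroxyls or the β-silyloxy group, and leaves C9 intact.

**Step 15**
Reactants: 21 protected target
Product: 22 target (CNP0221530.1)
Conditions: HF·pyridine, pyridine, THF, 0 °C → rt
Reagents that add atoms: none
Why: Buffered fluoride desilylation frees the C6 and C18 hydroxyls without base, so the butenolide γ-centre and the δ-hydroxy butenolide (retro-aldol) are not endangered.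

## Compound list

1 | 2-methylcyclopentane-1,3-dione | CC1C(=O)CCC1=O | starting material
2 | pent-1-en-3-one | CCC(=O)C=C | starting material
3 | 2-methyl-2-(3-oxopentyl)cyclopentane-1,3-dione | CCC(=O)CCC1(C)C(=O)CCC1=O | intermediate
4 | (7aS)-4,7a-dimethyl-2,3,7,7a-tetrahydro-1H-indene-1,5(6H)-dione | O=C1CC[C@]2(C)C(=O)CCC2=C1C | intermediate
5 | (1S,7aS)-4,7a-dimethyl-2,3,5,6,7,7a-hexahydro-1H-inden-1-ol | CC1=C2CC[C@H](O)[C@@]2(C)CCC1 | intermediate
6 | (1S,4R,7aS)-4-(hydroxymethyl)-4,7a-dimethyl-2,4,5,6,7,7a-hexahydro-1H-inden-1-ol | OC[C@]1(C)CCC[C@]2(C)[C@@H](O)CC=C12 | intermediate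
7 | 4α-(hydroxymethyl)-4β,10β-dimethyl-5α-H-hydrindane-6α,8β-diol | OC[C@]1(C)CCC[C@]2(C)[C@@H](O)C[C@H](O)[C@@H]12 | intermediate
8 | 6α,18-O-(tetraisopropyldisiloxane-1,3-diyl) ether of 7, 8β-OH | CC(C)[Si]1(C(C)C)OC[C@]2(C)CCC[C@]3(C)[C@@H](O)C[C@H](O[Si](C(C)C)(C(C)C)O1)[C@@H]23 | intermediate
9 | 6α,18-O-TIPDS trans-hydrindan-8-one | CC(C)[Si]1(C(C)C)OC[C@]2(C)CCC[C@]3(C)C(=O)C[C@H](O[Si](C(C)C)(C(C)C)O1)[C@@H]23 | intermediate
10 | vinylmagnesium bromide | C=C[Mg]Br | starting material
11 | 8α-vinyl-8β-hydroxy trans-hydrindane, 6α,18-O-TIPDS | CC(C)[Si]1(C(C)C)OC[C@]2(C)CCC[C@]3(C)[C@](O)(C=C)C[C@H](O[Si](C(C)C)(C(C)C)O1)[C@@H]23 | intermediate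
12 | 9-methylidene-8-oxo trans-decalin, 6α,18-O-TIPDS | CC(C)[Si]1(C(C)C)OC[C@]2(C)CCC[C@]3(C)C(=C)C(=O)C[C@H](O[Si](C(C)C)(C(C)C)O1)[C@@H]23 | intermediate
13 | 3-methylbut-2-enal | CC(C)=CC=O | starting material
14 | (E)-trimethyl[(3-methylbuta-1,3-dien-1-yl)oxy]silane | C=C(C)/C=C/O[Si](C)(C)C | intermediate
15 | C8 trimethylsilyl enol ether (Δ8(9)) of 16 | CC(C)[Si]1(C(C)C)OC[C@]2(C)CCC[C@]3(C)C(CC/C(C)=C/C=O)=C(O[Si](C)(C)C)C[C@H](O[Si](C(C)C)(C(C)C)O1)[C@@H]23 | intermediate
16 | 9β-[(3E)-3-methyl-5-oxopent-3-en-1-yl] trans-decalin-8-one, 9α-H, 6α,18-O-TIPDS | CC(C)[Si]1(C(C)C)OC[C@]2(C)CCC[C@]3(C)[C@@H](CC/C(C)=C/C=O)C(=O)C[C@H](O[Si](C(C)C)(C(C)C)O1)[C@@H]23 | intermediate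
17 | 4-methylfuran-2(5H)-one | CC1=CC(=O)OC1 | starting material
18 | trimethyl[(4-methylfuran-2-yl)oxy]silane | Cc1coc(O[Si](C)(C)C)c1 | intermediate
19 | 15-O-trimethylsilyl ether of 20 | CC(C)[Si]1(C(C)C)OC[C@]2(C)CCC[C@]3(C)[C@@H](CC/C(C)=C/[C@H](O[Si](C)(C)C)[C@H]4OC(=O)C=C4C)C(=O)C[C@H](O[Si](C(C)C)(C(C)C)O1)[C@@H]23 | intermediate
20 | (15S,16S)-15-hydroxy butenolide 8-ketone, 6α,18-O-TIPDS | CC(C)[Si]1(C(C)C)OC[C@]2(C)CCC[C@]3(C)[C@@H](CC/C(C)=C/[C@H](O)[C@H]4OC(=O)C=C4C)C(=O)C[C@H](O[Si](C(C)C)(C(C)C)O1)[C@@H]23 | intermediate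
21 | 6α,18-O-TIPDS-protected target (8(17)-methylidene) | CC(C)[Si]1(C(C)C)OC[C@]2(C)CCC[C@]3(C)[C@@H](CC/C(C)=C/[C@H](O)[C@H]4OC(=O)C=C4C)C(=C)C[C@H](O[Si](C(C)C)(C(C)C)O1)[C@@H]23 | intermediate
22 | CNP0221530.1 | C=C1C[C@H](O)[C@H]2[C@](C)(CO)CCC[C@]2(C)[C@H]1CC/C(C)=C/[C@H](O)[C@H]1OC(=O)C=C1C | target

## Step count and risks

Total steps: 15. Longest linear sequence: 13 (steps 1–9, 11, 13, 14, 15).

**Step 9 (the proposed new ring expansion).** Without the strain of a cyclobutanol the 1,2-shift may lose to allylic transposition or Wacker-type pathways. The fallback sets out from 11 and comes back at 12, using the Lewis-acid semipinacol rearrangement of a 2,3-epoxy alcohol, which is established for cyclopentanol-to-cyclohexanone expansion. Hydroxyl-directed epoxidation of the vinyl group (VO(acac)2, t-BuOOH, CH2Cl2) gives the epoxy alcohol F1 (either epoxide epimer serves). BF3·OEt2 (CH2Cl2, −78 °C) opens the epoxide at C9 with anti migration of C10 to give the 9β-(hydroxymethyl)-8-ketone F2. MsCl/Et3N gives the mesylate F3, which eliminates in the same flask to 12.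

**Step 11 (vinylogous Mukaiyama–Michael with an aldehyde-releasing nucleophile).** The product enal could react further with 14, the E/Z ratio of a 3-methyl-2-enal is not guaranteed, and this order forces the methylenation (step 14) late. The fallback sets out from 12 and comes back at 21. Methyl 3-methylbut-2-enoate F4 is converted (LDA, TMSCl, THF, −78 °C) into the silyl ketene acetal [(1-methoxy-3-methylbuta-1,3-dien-1-yl)oxy]trimethylsilane F5. Its γ-selective Mukaiyama–Michael addition to 12 (TMSOTf cat., then HCl) gives the (13E)-keto ester F6, whose ester cannot react further. Lombardo methylenation gives the 8(17)-methylidene ester F7, DIBAL-H (CH2Cl2, −78 °C) the allylic alcohol F8, and MnO2 the enal F9. The aldol reaction of step 13 on F9 with 18 then gives 21 directly.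

**Step 13 (C15/C16 control).** Threo selectivity and facial control are not secured for a β,β-disubstituted enal with a 4-methyl silyloxyfuran, and the decalin is too remote to help. The fallback sets out from 16 (with 18) and comes back at 20, giving up catalyst control. BF3·OEt2 (CH2Cl2, −78 °C) promotes the well-known threo-selective achiral addition, which gives 20 together with its (15R,16R)-threo diastereomer F10 in about equal amounts. The two are diastereomers and are separated by chromatography.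

## Further compounds

F1 | step 9 | 8β-hydroxy-8α-(oxiran-2-yl) trans-hydrindane, 6α,18-O-TIPDS (epoxide carbon as formed) | CC(C)[Si]1(C(C)C)OC[C@]2(C)CCC[C@]3(C)[C@](O)(C4CO4)C[C@H](O[Si](C(C)C)(C(C)C)O1)[C@@H]23
F2 | step 9 | 9β-(hydroxymethyl) trans-decalin-8-one, 6α,18-O-TIPDS | CC(C)[Si]1(C(C)C)OC[C@]2(C)CCC[C@]3(C)[C@@H](CO)C(=O)C[C@H](O[Si](C(C)C)(C(C)C)O1)[C@@H]23
F3 | step 9 | methanesulfonate of F2 | CC(C)[Si]1(C(C)C)OC[C@]2(C)CCC[C@]3(C)[C@@H](COS(C)(=O)=O)C(=O)C[C@H](O[Si](C(C)C)(C(C)C)O1)[C@@H]23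
F4 | step 11 | methyl 3-methylbut-2-enoate | COC(=O)C=C(C)C
F5 | step 11 | [(1-methoxy-3-methylbuta-1,3-dien-1-yl)oxy]trimethylsilane | COC(=CC(C)=C)O[Si](C)(C)C
F6 | step 11 | (13E)-methyl ester, 8-ketone, 6α,18-O-TIPDS | CC(C)[Si]1(C(C)C)OC[C@]2(C)CCC[C@]3(C)[C@@H](CC/C(C)=C/C(=O)OC)C(=O)C[C@H](O[Si](C(C)C)(C(C)C)O1)[C@@H]23
F7 | step 11 | (13E)-methyl ester, 8(17)-methylidene, 6α,18-O-TIPDS | CC(C)[Si]1(C(C)C)OC[C@]2(C)CCC[C@]3(C)[C@@H](CC/C(C)=C/C(=O)OC)C(=C)C[C@H](O[Si](C(C)C)(C(C)C)O1)[C@@H]23
F8 | step 11 | (13E)-15-ol, 8(17)-methylidene, 6α,18-O-TIPDS | CC(C)[Si]1(C(C)C)OC[C@]2(C)CCC[C@]3(C)[C@@H](CC/C(C)=C/CO)C(=C)C[C@H](O[Si](C(C)C)(C(C)C)O1)[C@@H]23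
F9 | step 11 | (13E)-15-al, 8(17)-methylidene, 6α,18-O-TIPDS | CC(C)[Si]1(C(C)C)OC[C@]2(C)CCC[C@]3(C)[C@@H](CC/C(C)=C/C=O)C(=C)C[C@H](O[Si](C(C)C)(C(C)C)O1)[C@@H]23
F10 | step 13 | (15R,16R)-diastereomer of 20 | CC(C)[Si]1(C(C)C)OC[C@]2(C)CCC[C@]3(C)[C@@H](CC/C(C)=C/[C@@H](O)[C@@H]4OC(=O)C=C4C)C(=O)C[C@H](O[Si](C(C)C)(C(C)C)O1)[C@@H]23
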